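## Retrosynthetic overview

1. The target comes from global hydrogenolysis of its octa-O-benzyl ether. The lower pyranone ring is closed last, by 6-endo opening of a (2R,3S)-aryl glycidyl ketone by the D-ring ortho-phenol.
2. The glycidyl ketone comes from a D-ring aryllithium (Br/Li exchange) and a (2R,3S)-glycidic Weinreb amide. Both stereocentres of the amide are set by a ketoreductase-catalysed dynamic kinetic reduction of an α-chloro-β-keto ester.
3. The upper 4-arylflavan-3-ol comes from hydroboration of a 4-aryl-flav-3-ene (C3 and C4 set from C2). The flavene comes from 1,2-addition of a D-ring Grignard reagent, metalated between its two oxygens, to an (S)-flavanone, followed by dehydration.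
4. The (S)-flavanone comes from a Pd/PyOX-catalysed asymmetric conjugate addition of a tris(benzyloxy)phenylboronic acid to 7-(benzyloxy)chromone (first stereocentre).
5. Ring order: upper pyran ring (present from the chromone), then the preformed D-ring arene is attached, then the lower pyranone ring.

Assumption: (R)-t-BuPyOX in step 5 and the anti-selective ketoreductase in step 14 are taken to be the catalyst antipodes that give the configurations drawn; if either sense is opposite, the mirror-image ligand or an enantiocomplementary enzyme is used.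

## Route

Step 1
Reactants: 1 5-bromo-1,2,3-trimethoxybenzene
Product: 2 5-bromobenzene-1,2,3-triol
Conditions: BBr3, CH2Cl2, −78 °C → rt; then H2O
Reagents that add atoms: none
Why: BBr3 cleavage of aryl methyl ethers (bromide attacks the O-methyl of the boron complex) frees the three phenols and leaves the aryl bromide untouched.

Step 2
Reactants: 2 5-bromobenzene-1,2,3-triol
Product: 3 5-bromo-1,2,3-tris(benzyloxy)benzene
Conditions: BnBr, K2CO3, DMF, 60 °C, N2
Reagents that add atoms: benzyl bromide BrCc1ccccc1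
Why: Williamson ether synthesis on the three phenoxides gives benzyl ethers that survive every later step and are removed by hydrogenolysis at the end.

Step 3
Reactants: 3 5-bromo-1,2,3-tris(benzyloxy)benzene
Product: 5 [3,4,5-tris(benzyloxy)phenyl]boronic acid, via aryllithium 4 (not isolated)
Conditions: n-BuLi, THF, −78 °C; B(Oi-Pr)3, −78 °C → rt; 1 M HCl
Reagents that add atoms: triisopropyl borate CC(C)OB(OC(C)C)OC(C)C; water O
Why: Fast Br/Li exchange followed by electrophilic borylation and hydrolysis of the borate ester is the standard route to an arylboronic acid.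

Step 4
Reactants: 6 7-hydroxy-4H-chromen-4-one
Product: 7 7-(benzyloxy)-4H-chromen-4-one
Conditions: BnBr, K2CO3, acetone, reflux
Reagents that add atoms: benzyl bromide BrCc1ccccc1
Why: Williamson ether synthesis on the acidic 7-phenol under mild carbonate conditions does not open the chromone ring.

Step 5
Reactants: 7 7-(benzyloxy)-4H-chromen-4-one; 5 [3,4,5-tris(benzyloxy)phenyl]boronic acid
Product: 8 (2S)-7-(benzyloxy)-2-[3,4,5-tris(benzyloxy)phenyl]-2,3-dihydro-4H-chromen-4-one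
Conditions: Pd(OCOCF3)2 (5 mol %), (R)-t-BuPyOX (6 mol %), NH4PF6 (30 mol %), H2O (5 equiv), ClCH2CH2Cl, 60 °C
Reagents that add atoms: none
Why: Pd(II)-catalysed asymmetric conjugate addition of an arylboronic acid to a chromone (Hayashi–Miyaura-type, Pd/PyOX variant): the chiral ligand selects the enone face in the aryl-palladium insertion and sets C2 as S, the first stereocentre.

Step 6
Reactants: 9 2-iodobenzene-1,3-diol
Product: 10 2-iodo-1,3-bis(methoxymethoxy)benzene
Conditions: MOMCl, i-Pr2NEt, CH2Cl2, 0 °C → rt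
Reagents that add atoms: chloromethyl methyl ether COCCl
Why: MOM acetal protection of both phenols gives ethers that tolerate organometallics and borane and can be removed with acid when the lower ring is closed.

Step 7
Reactants: 10 2-iodo-1,3-bis(methoxymethoxy)benzene
Product: 11 1-bromo-3-iodo-2,4-bis(methoxymethoxy)benzene
Conditions: NBS, MeCN, 0 °C → rt
Reagents that add atoms: N-bromosuccinimide O=C1CCC(=O)N1Br
Why: Electrophilic aromatic bromination goes to the only open position that is para to one alkoxy group and ortho to the other, and the first bromine deactivates the ring against a second.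

Step 8
Reactants: 11 1-bromo-3-iodo-2,4-bis(methoxymethoxy)benzene; 8 (2S)-7-(benzyloxy)-2-[3,4,5-tris(benzyloxy)phenyl]-2,3-dihydro-4H-chromen-4-one
Product: 13 (2S)-7-(benzyloxy)-4-[3-bromo-2,6-bis(methoxymethoxy)phenyl]-2-[3,4,5-tris(benzyloxy)phenyl]chroman-4-ol (both C-4 epimers), via arylmagnesium chloride 12 (not isolated)
Conditions: i-PrMgCl·LiCl, THF, −40 °C; LaCl3·2LiCl; then 8, −40 → 0 °C; aq NH4Cl
Reagents that add atoms: none
Why: Iodine–magnesium exchange (turbo-Grignard) is selective for the iodide flanked by two chelating MOM-oxy groups over the bromide, and the lanthanum-promoted 1,2-addition to the ketone suppresses enolisation; this fixes the C–C bond at the carbon between the two D-ring oxygens, and the new C4 centre is removed in step 9.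

Step 9
Reactants: 13 (2S)-7-(benzyloxy)-4-[3-bromo-2,6-bis(methoxymethoxy)phenyl]-2-[3,4,5-tris(benzyloxy)phenyl]chroman-4-ol
Product: 14 (2S)-7-(benzyloxy)-4-[3-bromo-2,6-bis(methoxymethoxy)phenyl]-2-[3,4,5-tris(benzyloxy)phenyl]-2H-chromene
Conditions: MsCl, Et3N, CH2Cl2, 0 °C → rt, dark
Reagents that add atoms: none
Why: E1-type dehydration of the doubly benzylic tertiary alcohol via its mesylate can only place the alkene at C3=C4 (the sole β-hydrogens), both epimers converge, and the basic, room-temperature conditions leave C2 untouched.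

Step 10
Reactants: 14 (2S)-7-(benzyloxy)-4-[3-bromo-2,6-bis(methoxymethoxy)phenyl]-2-[3,4,5-tris(benzyloxy)phenyl]-2H-chromene
Product: 16 (2R,3S,4S)-7-(benzyloxy)-4-[3-bromo-2,6-bis(methoxymethoxy)phenyl]-2-[3,4,5-tris(benzyloxy)phenyl]chroman-3-ol, via alkylborane 15 (not isolated)
Conditions: BH3·THF, THF, 0 °C → rt; then NaOH, H2O2, 0 °C
Reagents that add atoms: hydrogen peroxide OO
Why: Brown hydroboration–oxidation adds H and B syn, with boron at the less substituted C3 and on the face opposite the C2 aryl group, and oxidation with retention gives the 2,3-trans-3,4-trans alcohol, setting C3 (S) and C4 (S) from C2.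

Step 11
Reactants: 16 (2R,3S,4S)-7-(benzyloxy)-4-[3-bromo-2,6-bis(methoxymethoxy)phenyl]-2-[3,4,5-tris(benzyloxy)phenyl]chroman-3-ol
Product: 17 (2R,3S,4S)-3,7-bis(benzyloxy)-4-[3-bromo-2,6-bis(methoxymethoxy)phenyl]-2-[3,4,5-tris(benzyloxy)phenyl]chromane
Conditions: NaH, BnBr, Bu4NI (cat.), DMF, 0 °C → rt
Reagents that add atoms: benzyl bromide BrCc1ccccc1
Why: Williamson benzylation masks the secondary alcohol before the organolithium step and touches no stereocentre.

Step 12
Reactants: 18 3,4,5-tris(benzyloxy)benzoic acid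
Product: 20 methyl 3-oxo-3-[3,4,5-tris(benzyloxy)phenyl]propanoate, via acyl imidazolide 19 (not isolated)
Conditions: CDI, THF, rt; then KO2CCH2CO2Me, MgCl2, Et3N, MeCN, rt → 45 °C; 1 M HCl
Reagents that add atoms: potassium methyl malonate [K+].[O-]C(=O)CC(=O)OC
Why: Masamune–Brooks homologation: the magnesium malonate half-ester enolate is C-acylated by the imidazolide and decarboxylates to the β-keto ester.

Step 13
Reactants: 20 methyl 3-oxo-3-[3,4,5-tris(benzyloxy)phenyl]propanoate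
Product: 21 methyl 2-chloro-3-oxo-3-[3,4,5-tris(benzyloxy)phenyl]propanoate (racemic)
Conditions: SO2Cl2 (1.0 equiv), CH2Cl2, 0 °C
Reagents that add atoms: sulfuryl chloride ClS(Cl)(=O)=O
Why: Electrophilic α-chlorination of the enol of the β-keto ester is fast and stops at the monochloride with one equivalent; the new centre is configurationally labile.

Step 14
Reactants: 21 methyl 2-chloro-3-oxo-3-[3,4,5-tris(benzyloxy)phenyl]propanoate
Product: 22 methyl (2S,3S)-2-chloro-3-hydroxy-3-[3,4,5-tris(benzyloxy)phenyl]propanoate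
Conditions: ketoreductase (KRED, NADPH-dependent, anti-selective), NADP+ (cat.), i-PrOH, phosphate buffer pH 6.5/toluene, 30 °C
Reagents that add atoms: none
Why: Enzymatic dynamic kinetic resolution by a ketoreductase (oxidoreductase class): the chloro keto ester racemises through its enol while the enzyme reduces one enantiomer from one face, setting C2 (S) and C3 (S) of the anti-chlorohydrin together, as in the known reduction of the 4-methoxyphenyl analogue.

Step 15
Reactants: 22 methyl (2S,3S)-2-chloro-3-hydroxy-3-[3,4,5-tris(benzyloxy)phenyl]propanoate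
Product: 23 methyl (2R,3S)-3-[3,4,5-tris(benzyloxy)phenyl]oxirane-2-carboxylate
Conditions: K2CO3, MeOH, 0 °C
Reagents that add atoms: none
Why: Intramolecular Williamson (SN2) ring closure inverts C2 and keeps C3, so the anti-chlorohydrin gives the trans-glycidate.

Step 16
Reactants: 23 methyl (2R,3S)-3-[3,4,5-tris(benzyloxy)phenyl]oxirane-2-carboxylate
Product: 24 potassium (2R,3S)-3-[3,4,5-tris(benzyloxy)phenyl]oxirane-2-carboxylate
Conditions: KOH (1.05 equiv), EtOH/THF, 0 °C
Reagents that add atoms: potassium hydroxide [K+].[OH-]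
Why: Saponification at the ester carbonyl gives the glycidate salt, which is stable as long as it is never acidified to the free acid.

Step 17
Reactants: 24 potassium (2R,3S)-3-[3,4,5-tris(benzyloxy)phenyl]oxirane-2-carboxylate
Product: 25 (2R,3S)-N-methoxy-N-methyl-3-[3,4,5-tris(benzyloxy)phenyl]oxirane-2-carboxamide
Conditions: MeNHOMe·HCl, EDC·HCl, HOBt, N-methylmorpholine, CH2Cl2, 0 °C → rt
Reagents that add atoms: N,O-dimethylhydroxylamine hydrochloride CNOC.Cl
Why: Carbodiimide amide coupling through the HOBt ester gives the Weinreb amide under near-neutral conditions that do not open the epoxide.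

Step 18
Reactants: 17 (2R,3S,4S)-3,7-bis(benzyloxy)-4-[3-bromo-2,6-bis(methoxymethoxy)phenyl]-2-[3,4,5-tris(benzyloxy)phenyl]chromane; 25 (2R,3S)-N-methoxy-N-methyl-3-[3,4,5-tris(benzyloxy)phenyl]oxirane-2-carboxamide
Product: 27 {3-[(2R,3S,4S)-3,7-bis(benzyloxy)-2-[3,4,5-tris(benzyloxy)phenyl]chroman-4-yl]-2,4-bis(methoxymethoxy)phenyl}[(2R,3S)-3-[3,4,5-tris(benzyloxy)phenyl]oxiran-2-yl]methanone, via aryllithium 26 (not isolated)
Conditions: n-BuLi, THF, −78 °C; then 25, −78 °C; aq NH4Cl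
Reagents that add atoms: none
Why: Br/Li exchange ortho to the MOM-oxy group followed by Weinreb ketone synthesis: the chelated tetrahedral adduct prevents over-addition and the epoxide is inert at −78 °C, so both epoxide centres are carried over unchanged.

Step 19
Reactants: 27 {3-[(2R,3S,4S)-3,7-bis(benzyloxy)-2-[3,4,5-tris(benzyloxy)phenyl]chroman-4-yl]-2,4-bis(methoxymethoxy)phenyl}[(2R,3S)-3-[3,4,5-tris(benzyloxy)phenyl]oxiran-2-yl]methanone
Product: 29 (2R,3R)-8-[(2R,3S,4S)-3,7-bis(benzyloxy)-2-[3,4,5-tris(benzyloxy)phenyl]chroman-4-yl]-3,7-dihydroxy-2-[3,4,5-tris(benzyloxy)phenyl]chroman-4-one, via epoxy ketone diphenol 28 (not isolated)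
Conditions: HCl (conc., 5 equiv), MeOH/THF, 45 °C
Reagents that add atoms: none
Why: Acid cleaves both MOM acetals and the freed ortho-phenol opens the epoxide 6-endo at the benzylic carbon with inversion (the ring closure of the chalcone-epoxide route to dihydroflavonols), giving the 2,3-trans (2R,3R) ring while C3 is never broken.

Step 20
Reactants: 29 (2R,3R)-8-[(2R,3S,4S)-3,7-bis(benzyloxy)-2-[3,4,5-tris(benzyloxy)phenyl]chroman-4-yl]-3,7-dihydroxy-2-[3,4,5-tris(benzyloxy)phenyl]chroman-4-one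
Product: 30 (2R,3R)-8-[(2R,3S,4S)-3,7-dihydroxy-2-(3,4,5-trihydroxyphenyl)chroman-4-yl]-3,7-dihydroxy-2-(3,4,5-trihydroxyphenyl)chroman-4-one (CNP0321606.1)
Conditions: H2 (1 atm), Pd(OH)2/C, THF/MeOH, rt
Reagents that add atoms: none
Why: Catalytic hydrogenolysis removes all eight benzyl ethers under neutral conditions that leave the vinylogous-ester ketone, the ring C–O bonds and all five stereocentres intact.

## Compound list

1 | 5-bromo-1,2,3-trimethoxybenzene | COc1cc(Br)cc(OC)c1OC | starting material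
2 | 5-bromobenzene-1,2,3-triol | Oc1cc(Br)cc(O)c1O | intermediate
3 | 5-bromo-1,2,3-tris(benzyloxy)benzene | Brc1cc(OCc2ccccc2)c(OCc2ccccc2)c(OCc2ccccc2)c1 | intermediate
4 | [3,4,5-tris(benzyloxy)phenyl]lithium | [Li]c1cc(OCc2ccccc2)c(OCc2ccccc2)c(OCc2ccccc2)c1 | intermediate
5 | [3,4,5-tris(benzyloxy)phenyl]boronic acid | OB(O)c1cc(OCc2ccccc2)c(OCc2ccccc2)c(OCc2ccccc2)c1 | intermediate
6 | 7-hydroxy-4H-chromen-4-one | O=c1ccoc2cc(O)ccc12 | starting material
7 | 7-(benzyloxy)-4H-chromen-4-one | O=c1ccoc2cc(OCc3ccccc3)ccc12 | intermediate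
8 | (2S)-7-(benzyloxy)-2-[3,4,5-tris(benzyloxy)phenyl]-2,3-dihydro-4H-chromen-4-one | O=C1C[C@@H](c2cc(OCc3ccccc3)c(OCc3ccccc3)c(OCc3ccccc3)c2)Oc2cc(OCc3ccccc3)ccc12 | intermediate
9 | 2-iodobenzene-1,3-diol | Oc1cccc(O)c1I | starting material
10 | 2-iodo-1,3-bis(methoxymethoxy)benzene | COCOc1cccc(OCOC)c1I | intermediate
11 | 1-bromo-3-iodo-2,4-bis(methoxymethoxy)benzene | COCOc1ccc(Br)c(OCOC)c1I | intermediate
12 | [3-bromo-2,6-bis(methoxymethoxy)phenyl]magnesium chloride | COCOc1ccc(Br)c(OCOC)c1[Mg]Cl | intermediate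
13 | (2S)-7-(benzyloxy)-4-[3-bromo-2,6-bis(methoxymethoxy)phenyl]-2-[3,4,5-tris(benzyloxy)phenyl]chroman-4-ol (C-4 epimers) | OC1(c2c(OCOC)ccc(Br)c2OCOC)C[C@@H](c2cc(OCc3ccccc3)c(OCc3ccccc3)c(OCc3ccccc3)c2)Oc2cc(OCc3ccccc3)ccc21 | intermediate
14 | (2S)-7-(benzyloxy)-4-[3-bromo-2,6-bis(methoxymethoxy)phenyl]-2-[3,4,5-tris(benzyloxy)phenyl]-2H-chromene | COCOc1ccc(Br)c(OCOC)c1C1=C[C@@H](c2cc(OCc3ccccc3)c(OCc3ccccc3)c(OCc3ccccc3)c2)Oc2cc(OCc3ccccc3)ccc21 | intermediate
15 | [(2S,3S,4S)-7-(benzyloxy)-4-[3-bromo-2,6-bis(methoxymethoxy)phenyl]-2-[3,4,5-tris(benzyloxy)phenyl]chroman-3-yl]borane (same spatial arrangement as 16; the C2 descriptor changes because boron ranks below carbon) | COCOc1ccc(Br)c(OCOC)c1[C@@H]1c2ccc(OCc3ccccc3)cc2O[C@H](c2cc(OCc3ccccc3)c(OCc3ccccc3)c(OCc3ccccc3)c2)[C@H]1B | intermediate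
16 | (2R,3S,4S)-7-(benzyloxy)-4-[3-bromo-2,6-bis(methoxymethoxy)phenyl]-2-[3,4,5-tris(benzyloxy)phenyl]chroman-3-ol | COCOc1ccc(Br)c(OCOC)c1[C@@H]1c2ccc(OCc3ccccc3)cc2O[C@H](c2cc(OCc3ccccc3)c(OCc3ccccc3)c(OCc3ccccc3)c2)[C@H]1O | intermediate
17 | (2R,3S,4S)-3,7-bis(benzyloxy)-4-[3-bromo-2,6-bis(methoxymethoxy)phenyl]-2-[3,4,5-tris(benzyloxy)phenyl]chromane | COCOc1ccc(Br)c(OCOC)c1[C@@H]1c2ccc(OCc3ccccc3)cc2O[C@H](c2cc(OCc3ccccc3)c(OCc3ccccc3)c(OCc3ccccc3)c2)[C@H]1OCc1ccccc1 | intermediate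
18 | 3,4,5-tris(benzyloxy)benzoic acid | OC(=O)c1cc(OCc2ccccc2)c(OCc2ccccc2)c(OCc2ccccc2)c1 | starting material
19 | 1-[3,4,5-tris(benzyloxy)benzoyl]-1H-imidazole | O=C(c1cc(OCc2ccccc2)c(OCc2ccccc2)c(OCc2ccccc2)c1)n1ccnc1 | intermediate
20 | methyl 3-oxo-3-[3,4,5-tris(benzyloxy)phenyl]propanoate | COC(=O)CC(=O)c1cc(OCc2ccccc2)c(OCc2ccccc2)c(OCc2ccccc2)c1 | intermediate
21 | methyl 2-chloro-3-oxo-3-[3,4,5-tris(benzyloxy)phenyl]propanoate (racemic, configurationally labile) | COC(=O)C(Cl)C(=O)c1cc(OCc2ccccc2)c(OCc2ccccc2)c(OCc2ccccc2)c1 | intermediate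
22 | methyl (2S,3S)-2-chloro-3-hydroxy-3-[3,4,5-tris(benzyloxy)phenyl]propanoate | COC(=O)[C@@H](Cl)[C@@H](O)c1cc(OCc2ccccc2)c(OCc2ccccc2)c(OCc2ccccc2)c1 | intermediate
23 | methyl (2R,3S)-3-[3,4,5-tris(benzyloxy)phenyl]oxirane-2-carboxylate | COC(=O)[C@@H]1O[C@H]1c1cc(OCc2ccccc2)c(OCc2ccccc2)c(OCc2ccccc2)c1 | intermediate
24 | potassium (2R,3S)-3-[3,4,5-tris(benzyloxy)phenyl]oxirane-2-carboxylate | [K+].[O-]C(=O)[C@@H]1O[C@H]1c1cc(OCc2ccccc2)c(OCc2ccccc2)c(OCc2ccccc2)c1 | intermediate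
25 | (2R,3S)-N-methoxy-N-methyl-3-[3,4,5-tris(benzyloxy)phenyl]oxirane-2-carboxamide | CON(C)C(=O)[C@@H]1O[C@H]1c1cc(OCc2ccccc2)c(OCc2ccccc2)c(OCc2ccccc2)c1 | intermediate
26 | {3-[(2R,3S,4S)-3,7-bis(benzyloxy)-2-[3,4,5-tris(benzyloxy)phenyl]chroman-4-yl]-2,4-bis(methoxymethoxy)phenyl}lithium | [Li]c1ccc(OCOC)c([C@@H]2c3ccc(OCc4ccccc4)cc3O[C@H](c3cc(OCc4ccccc4)c(OCc4ccccc4)c(OCc4ccccc4)c3)[C@H]2OCc2ccccc2)c1OCOC | intermediate
27 | {3-[(2R,3S,4S)-3,7-bis(benzyloxy)-2-[3,4,5-tris(benzyloxy)phenyl]chroman-4-yl]-2,4-bis(methoxymethoxy)phenyl}[(2R,3S)-3-[3,4,5-tris(benzyloxy)phenyl]oxiran-2-yl]methanone | O=C([C@@H]1O[C@H]1c1cc(OCc2ccccc2)c(OCc2ccccc2)c(OCc2ccccc2)c1)c1ccc(OCOC)c([C@@H]2c3ccc(OCc4ccccc4)cc3O[C@H](c3cc(OCc4ccccc4)c(OCc4ccccc4)c(OCc4ccccc4)c3)[C@H]2OCc2ccccc2)c1OCOC | intermediate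
28 | {3-[(2R,3S,4S)-3,7-bis(benzyloxy)-2-[3,4,5-tris(benzyloxy)phenyl]chroman-4-yl]-2,4-dihydroxyphenyl}[(2R,3S)-3-[3,4,5-tris(benzyloxy)phenyl]oxiran-2-yl]methanone | O=C([C@@H]1O[C@H]1c1cc(OCc2ccccc2)c(OCc2ccccc2)c(OCc2ccccc2)c1)c1ccc(O)c([C@@H]2c3ccc(OCc4ccccc4)cc3O[C@H](c3cc(OCc4ccccc4)c(OCc4ccccc4)c(OCc4ccccc4)c3)[C@H]2OCc2ccccc2)c1O | intermediate
29 | (2R,3R)-8-[(2R,3S,4S)-3,7-bis(benzyloxy)-2-[3,4,5-tris(benzyloxy)phenyl]chroman-4-yl]-3,7-dihydroxy-2-[3,4,5-tris(benzyloxy)phenyl]chroman-4-one | O=C1c2ccc(O)c([C@@H]3c4ccc(OCc5ccccc5)cc4O[C@H](c4cc(OCc5ccccc5)c(OCc5ccccc5)c(OCc5ccccc5)c4)[C@H]3OCc3ccccc3)c2O[C@H](c2cc(OCc3ccccc3)c(OCc3ccccc3)c(OCc3ccccc3)c2)[C@H]1O | intermediate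
30 | (2R,3R)-8-[(2R,3S,4S)-3,7-dihydroxy-2-(3,4,5-trihydroxyphenyl)chroman-4-yl]-3,7-dihydroxy-2-(3,4,5-trihydroxyphenyl)chroman-4-one | O=C1c2ccc(O)c([C@@H]3c4ccc(O)cc4O[C@H](c4cc(O)c(O)c(O)c4)[C@H]3O)c2O[C@H](c2cc(O)c(O)c(O)c2)[C@H]1O | target

## Step count and risks

Total step count: 20. Longest linear sequence: 11 steps (1 → 2 → 3 → 5 → 8 → 13 → 14 → 16 → 17 → 27 → 29 → 30; steps 1, 2, 3, 5, 8, 9, 10, 11, 18, 19, 20).

Risk 1, step 8. The doubly ortho-substituted aryl nucleophile may enolise the electron-rich ketone (ring opening to the chalcone) instead of adding to it. The fallback sets out from flavanone 8 together with Grignard reagent 12 and comes back at chromene 14. Ketone 8 is O-triflated with Tf2O and 2,6-di-tert-butyl-4-methylpyridine in CH2Cl2 at 0 °C, without an enolate, to give (2S)-7-(benzyloxy)-2-[3,4,5-tris(benzyloxy)phenyl]-2H-chromen-4-yl trifluoromethanesulfonate F1. Grignard reagent 12 is transmetalated with ZnCl2 to [3-bromo-2,6-bis(methoxymethoxy)phenyl]zinc chloride F2. Negishi cross-coupling of F1 with F2 (Pd(PPh3)4, LiCl, THF, 50 °C) then gives 14 directly, because the enol triflate undergoes oxidative addition faster than the electron-rich aryl bromide. This replaces carbonyl addition and dehydration (steps 8 and 9) by an sp2–sp2 coupling.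

Risk 2, step 14. The ketoreductase may not accept the bulky tris(benzyloxy)phenyl substrate or may give poor anti selectivity. The fallback sets out from bromide 3 and comes back at glycidate 23. Aryllithium 4 (from 3 and n-BuLi) is formylated with DMF to 3,4,5-tris(benzyloxy)benzaldehyde F3. Darzens condensation of F3 with methyl chloroacetate and NaOMe in MeOH gives racemic methyl trans-3-[3,4,5-tris(benzyloxy)phenyl]oxirane-2-carboxylate F4. A lipase (hydrolase class, for example Serratia marcescens lipase in toluene/phosphate buffer) then hydrolyses only the (2S,3R)-ester, by analogy with the 4-methoxyphenyl glycidate. The hydrolysed enantiomer, (2S,3R)-3-[3,4,5-tris(benzyloxy)phenyl]oxirane-2-carboxylic acid F5, is washed out with aqueous base and leaves ester 23. This replaces steps 12 to 15 by a Darzens condensation and an enzymatic kinetic resolution, at the cost of half the material.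

Risk 3, step 19. Acid may open the epoxide with chloride or methanol before the ortho MOM group is off, giving cis/trans mixtures or ring-contracted benzofuranones. The fallback sets out from epoxy ketone 27 and comes back at 29. Phenylmethanethiol with SnCl4 (CH2Cl2, −20 °C) opens the epoxide at the benzylic carbon and strips both MOM groups in the same operation. This gives (2S,3RS)-3-(benzylsulfanyl)-1-{3-[(2R,3S,4S)-3,7-bis(benzyloxy)-2-[3,4,5-tris(benzyloxy)phenyl]chroman-4-yl]-2,4-dihydroxyphenyl}-2-hydroxy-3-[3,4,5-tris(benzyloxy)phenyl]propan-1-one F6, in which the hydroxyl-bearing carbon is spatially unchanged. The thiophilic Lewis acid AgBF4 (CH2Cl2, 0 °C) then ionises the thioether, and the ortho-phenol closes the ring to mainly the 2,3-trans product 29, with the minor 2,3-cis isomer removed by chromatography. This replaces direct acid cyclisation by a thioether intermediate and a separate ring closure.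

## Further compounds

F1 | step 8 | (2S)-7-(benzyloxy)-2-[3,4,5-tris(benzyloxy)phenyl]-2H-chromen-4-yl trifluoromethanesulfonate | FC(F)(F)S(=O)(=O)OC1=C[C@@H](c2cc(OCc3ccccc3)c(OCc3ccccc3)c(OCc3ccccc3)c2)Oc2cc(OCc3ccccc3)ccc21
F2 | step 8 | [3-bromo-2,6-bis(methoxymethoxy)phenyl]zinc chloride | COCOc1ccc(Br)c(OCOC)c1[Zn]Cl
F3 | step 14 | 3,4,5-tris(benzyloxy)benzaldehyde | O=Cc1cc(OCc2ccccc2)c(OCc2ccccc2)c(OCc2ccccc2)c1
F4 | step 14 | methyl trans-3-[3,4,5-tris(benzyloxy)phenyl]oxirane-2-carboxylate (racemate, both enantiomers written) | COC(=O)[C@@H]1O[C@H]1c1cc(OCc2ccccc2)c(OCc2ccccc2)c(OCc2ccccc2)c1.COC(=O)[C@H]1O[C@@H]1c1cc(OCc2ccccc2)c(OCc2ccccc2)c(OCc2ccccc2)c1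
F5 | step 14 | (2S,3R)-3-[3,4,5-tris(benzyloxy)phenyl]oxirane-2-carboxylic acid | OC(=O)[C@H]1O[C@@H]1c1cc(OCc2ccccc2)c(OCc2ccccc2)c(OCc2ccccc2)c1
F6 | step 19 | (2S,3RS)-3-(benzylsulfanyl)-1-{3-[(2R,3S,4S)-3,7-bis(benzyloxy)-2-[3,4,5-tris(benzyloxy)phenyl]chroman-4-yl]-2,4-dihydroxyphenyl}-2-hydroxy-3-[3,4,5-tris(benzyloxy)phenyl]propan-1-one | O=C([C@H](O)C(SCc1ccccc1)c1cc(OCc2ccccc2)c(OCc2ccccc2)c(OCc2ccccc2)c1)c1ccc(O)c([C@@H]2c3ccc(OCc4ccccc4)cc3O[C@H](c3cc(OCc4ccccc4)c(OCc4ccccc4)c(OCc4ccccc4)c3)[C@H]2OCc2ccccc2)c1O
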